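The numbers in the tables are simulated for substances that don't exist.

A small charge of catalyst, 0.11 mM, faced 22.0 mM of substrates in the flask, which repeats the west run with each substrate at half the concentration.

| flask | left-handed substrate | right-handed substrate | gas | catalyst | added ligand | remark | time |
|---|---|---|---|---|---|---|---|
| west | 0.022 M | 0.022 M | 1 mM (held) | 0.11 mM (in portions, 3) | 0.19 mM | run made earlier; portions every 3.0 min |  |
| flask | 0.011 M | 0.011 M | 1.0 mM (held) | 0.11 mM (in portions, 3) | 0.19 mM | the portions of catalyst follow each other after 3.0 min, the first at the start | 80 min |

west run (percent of the left-handed substrate and right-handed substrate together charged)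

| time / min | right-handed product / % | left-handed substrate / % | left-handed product / % | right-handed substrate / % |
|---|---|---|---|---|
| 5.00 | 0.2 | 47.9 | 1.2 | 50.1 |
| 10.0 | 0.7 | 44.5 | 6.1 | 47.8 |
| 15.0 | 1.1 | 42.1 | 8.6 | 47.2 |
| 20.0 | 2.9 | 38.6 | 12.7 | 45.8 |
| 25.0 | 2.1 | 35.9 | 17.0 | 44.3 |

(readings scatter by 0.5 percentage points)

- catalyst is single-handed; left-handed substrate and right-handed substrate are mirror images of each other, charged as a racemate, each of them at the stated concentration
- at the start none of the gas is in solution

* the species in which most of what was charged as left-handed substrate and right-handed substrate together, at 80 min sits (right-handed product / right-handed substrate / left-handed product / left-handed substrate)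
* the largest share itself, whichever of these holds it, in percent of the left-handed substrate and right-handed substrate together charged

I ordered the times from the shortest. The portions ended at 6.00 min, and by 5.00 min the west run still held 98.0 % of its charge as substrates, so the start cost little. The slow rung was the pool, the two substrates together. I called pool life the time in which a first-order loss shrinks them by the factor e; between the first and last west readings it came to 99.8 min. Those readings span 20.0 % of it, too little to prove an order, so first order (pseudo-first-order, with catalyst and gas as in the west run) was my judgement. Percentages then run alike in both flasks. Integrated, the rate left a pool of 46.2 % at 80 min. The last two west readings sent 85.6 % of product to the left-handed form, so I expected 46.0 % of left-handed product, more than the 25.5 % I gave the right-handed substrate.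

The forecast named left-handed product at 68 %, since the reaction “looks close to zero order in substrate”; its number stands near a straight line through the last two readings of left-handed product. My figure was lower.

The flask gave left-handed product at 44.3 %, below the forecast, with a pool of 47.5 %.

    reagent + catalyst + left-handed substrate → catalyst + left-handed product (k = 7200 M⁻² s⁻¹)
    reagent + catalyst + right-handed substrate → catalyst + right-handed product (k = 1100 M⁻² s⁻¹)
    left-handed substrate ⇌ right-handed substrate (k = 4.90 × 10⁻⁴ s⁻¹)
    gas ⇌ reagent, rate k4*(csat - [reagent]) (kL = 0.300 s⁻¹)
    catalyst + added ligand ⇌ idle complex, settled at all times (K = 13000 M⁻¹)

In the flask, left-handed substrate had a half-life by its step to left-handed product of 38 min at 30.9 min and still 38 min at 80.0 min, longer than the 24 min of its forward step to right-handed substrate alone. Net, 15.0 % of the charge passed from right-handed to left-handed substrate. Read at 30 min, the same flask had a pool of 76.7 %, where the pool life gives 76.3 %.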